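**Retrosynthetic overview**
1. The target is one benzene ring, numbered here C1 (OH), C2 (tricosyl), C3 (H), C4 (OMe), C5 (H), C6 (OMe). The plan rests on its oxygen pattern: the C1 and C4 oxygens are para and the C6 methoxy sits next to C1, which is the pattern a 3-methoxy-4-oxy-4-alkenylcyclobutenone gives on ring expansion.
2. Endgame: C1–OH comes from a C1–OSi ether and C4–OMe from a free C4–OH. That 4-silyloxyphenol is disconnected at the C3–C4 bond (alkene CH2 to ketene carbon) back to a 4-silyloxy-3-methoxy-4-(pentacos-1-en-2-yl)cyclobut-2-enone.
3. The cyclobutenone is cut at the bond between its carbinol carbon (future C1) and the alkenyl carbon (future C2), giving methyl semisquarate (from dimethyl squarate) and 2-lithiopentacos-1-ene.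
4. The alkenyl bromide behind that lithium reagent comes from docosylmagnesium bromide and 2,3-dibromopropene.
5. Ring order: the four-membered ring is purchased; the benzene ring, the only ring of the target, is made once, in a single thermal step.

Key step: step 5

Remark: compounds 2 and 9 to 11 carry one stereocentre and are carried as racemates (SMILES show one enantiomer). The centre disappears in step 5 and the target is achiral.

**Route**

Step 1
Reactants: 1 dimethyl squarate
Product: 3 3-methoxycyclobut-3-ene-1,2-dione (methyl semisquarate), via hydroxycyclobutenone 2 (not isolated)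
Conditions: LiAlH(OtBu)3 (1.05 equiv), THF, –78 → –20 °C; then 6 M aq HCl, CH2Cl2, 0 °C → rt
Reagents that add atoms: water, SMILES O (supplies the new carbonyl oxygen)
Why: Bulky LiAlH(OtBu)3 delivers one hydride to one squarate carbonyl (1,2-reduction) and stops at racemic carbinol 2, whose acid-promoted ionisation gives a methoxy-stabilised cation that water captures and that collapses with loss of methanol to the 1,2-dione (squarate-to-semisquarate reduction–hydrolysis), erasing the stereocentre.

Step 2
Reactants: 4 1-bromodocosane; 5 2,3-dibromopropene
Product: 7 2-bromopentacos-1-ene, via docosylmagnesium bromide 6 (not isolated)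
Conditions: Mg, THF, 50 °C; then 5 (1.3 equiv), CuI (5 mol%), THF, 0 °C → rt
Reagents that add atoms: none
Why: Magnesium insertion gives the primary Grignard reagent, which under CuI catalysis displaces the allylic bromide of 5 (copper-catalysed allylic substitution; direct and allylically transposed attack give the same 2-bromo-1-alkene) while the vinylic C–Br bond is inert.

Step 3
Reactants: 7 2-bromopentacos-1-ene; 3 3-methoxycyclobut-3-ene-1,2-dione
Product: 10 4-hydroxy-3-methoxy-4-(pentacos-1-en-2-yl)cyclobut-2-en-1-one (racemic), via 2-lithiopentacos-1-ene 8 (not isolated), via lithium alkoxide 9 (not isolated)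
Conditions: t-BuLi (2.0 equiv), Et2O (dilute), –78 → –40 °C; cannulate into 3 (1.2 equiv), THF, –78 °C; sat. aq NH4Cl, –78 °C → rt
Reagents that add atoms: none
Why: Halogen–lithium exchange gives the 2-lithio-1-alkene, which adds 1,2 to the ketone-type carbonyl next to the methoxy-bearing carbon and not to the less electrophilic vinylogous ester carbonyl (organolithium carbonyl addition as practised on squarate esters); the new quaternary carbinol centre forms without control and is racemic.

Step 4
Reactants: 10 4-hydroxy-3-methoxy-4-(pentacos-1-en-2-yl)cyclobut-2-en-1-one
Product: 11 4-(tert-butyldimethylsilyloxy)-3-methoxy-4-(pentacos-1-en-2-yl)cyclobut-2-en-1-one (racemic)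
Conditions: TBSOTf (1.3 equiv), 2,6-lutidine (2 equiv), CH2Cl2, –78 → 0 °C
Reagents that add atoms: tert-butyldimethylsilyl trifluoromethanesulfonate (TBSOTf), CC(C)(C)[Si](C)(C)OS(=O)(=O)C(F)(F)F
Why: A silyl triflate with a hindered pyridine base silylates tertiary alcohols at low temperature (O-silylation), so the base-labile hydroxycyclobutenone never meets a strong base and the stereocentre is untouched.

Step 5
Reactants: 11 4-(tert-butyldimethylsilyloxy)-3-methoxy-4-(pentacos-1-en-2-yl)cyclobut-2-en-1-one
Product: 14 4-(tert-butyldimethylsilyloxy)-3-methoxy-5-tricosylphenol, via dienylketene 12 (not isolated), via cyclohexadienone 13 (not isolated)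
Conditions: toluene (0.01 M, degassed), 110 °C
Reagents that add atoms: none
Why: Heat drives a conrotatory 4π electrocyclic opening of the cyclobutenone bond between the carbonyl carbon and the silyloxy-bearing carbon, giving dienylketene 12 in which the ketene, the enol ether C=C and the 1,1-disubstituted alkene form a hexatriene. A thermal disrotatory 6π electrocyclisation then joins the ketene carbon to the terminal alkene CH2 (the C3–C4 bond), closing the six-membered carbocycle as cyclohexa-2,4-dienone 13, and enolisation aromatises it to phenol 14. The reaction type is the Moore rearrangement, the thermal ring expansion of squarate-derived 4-alkenyl-4-oxycyclobutenones to hydroquinone derivatives, and 4-silyloxy substrates giving monosilylated hydroquinones are the closest cases. No stereocentre is created, and the racemic carbinol centre of 11 disappears on aromatisation. The selectivity required is torquoselectivity in the ring opening: the silyloxy group, the better π-donor on the breaking bond, rotates outward, so the alkenyl group turns inward and sits cis to the ketene, the only geometry able to cyclise. Connectivity then fixes the regiochemistry, the carbinol carbon becoming C1 with its silyl ether, the ketene carbon C4 with a free hydroxyl, the alkene carbons C2 (chain) and C3, and the methoxy carbon C6, so the two para oxygens emerge differentiated.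

Step 6
Reactants: 14 4-(tert-butyldimethylsilyloxy)-3-methoxy-5-tricosylphenol
Product: 15 tert-butyl(2,4-dimethoxy-6-tricosylphenoxy)dimethylsilane
Conditions: MeI (3 equiv), K2CO3 (2 equiv), dry acetone, rt → 40 °C
Reagents that add atoms: methyl iodide, CI
Why: Williamson ether synthesis on the single free phenol (C4–OH); the aryl silyl ether at C1 is shielded by its two ortho substituents and should survive anhydrous K2CO3 in acetone.

Step 7
Reactants: 15 tert-butyl(2,4-dimethoxy-6-tricosylphenoxy)dimethylsilane
Product: 16 2,4-dimethoxy-6-tricosylphenol (target)
Conditions: TBAF (1.2 equiv), AcOH (1.2 equiv), THF, 0 °C → rt, under argon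
Reagents that add atoms: none
Why: Fluoride-mediated Si–O cleavage of the aryl silyl ether (desilylation), buffered with acetic acid so that the electron-rich phenol is released protonated and not as an oxidisable phenoxide; the methyl ethers are inert.

**Compound list**
1 | dimethyl squarate (3,4-dimethoxycyclobut-3-ene-1,2-dione) | COC1=C(OC)C(=O)C1=O | starting material
2 | 4-hydroxy-2,3-dimethoxycyclobut-2-en-1-one (racemic, one enantiomer drawn) | COC1=C(OC)[C@@H](O)C1=O | intermediate (not isolated)
3 | 3-methoxycyclobut-3-ene-1,2-dione (methyl semisquarate) | COC1=CC(=O)C1=O | intermediate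
4 | 1-bromodocosane | CCCCCCCCCCCCCCCCCCCCCCBr | starting material
5 | 2,3-dibromopropene | C=C(Br)CBr | starting material
6 | docosylmagnesium bromide | CCCCCCCCCCCCCCCCCCCCCC[Mg]Br | intermediate (not isolated)
7 | 2-bromopentacos-1-ene | C=C(Br)CCCCCCCCCCCCCCCCCCCCCCC | intermediate
8 | 2-lithiopentacos-1-ene | C=C([Li])CCCCCCCCCCCCCCCCCCCCCCC | intermediate (not isolated)
9 | lithium 2-methoxy-4-oxo-1-(pentacos-1-en-2-yl)cyclobut-2-en-1-olate (racemic, one enantiomer drawn) | C=C(CCCCCCCCCCCCCCCCCCCCCCC)[C@]1([O-])C(OC)=CC1=O.[Li+] | intermediate (not isolated)
10 | 4-hydroxy-3-methoxy-4-(pentacos-1-en-2-yl)cyclobut-2-en-1-one (racemic, one enantiomer drawn) | C=C(CCCCCCCCCCCCCCCCCCCCCCC)[C@]1(O)C(OC)=CC1=O | intermediate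
11 | 4-(tert-butyldimethylsilyloxy)-3-methoxy-4-(pentacos-1-en-2-yl)cyclobut-2-en-1-one (racemic, one enantiomer drawn) | C=C(CCCCCCCCCCCCCCCCCCCCCCC)[C@]1(O[Si](C)(C)C(C)(C)C)C(OC)=CC1=O | intermediate (key-step precursor)
12 | (3Z)-4-(tert-butyldimethylsilyloxy)-3-methoxy-5-methylideneoctacosa-1,3-dien-1-one (dienylketene) | O=C=C/C(OC)=C(O[Si](C)(C)C(C)(C)C)\C(=C)CCCCCCCCCCCCCCCCCCCCCCC | intermediate (not isolated)
13 | 4-(tert-butyldimethylsilyloxy)-3-methoxy-5-tricosylcyclohexa-2,4-dien-1-one | O=C1C=C(OC)C(O[Si](C)(C)C(C)(C)C)=C(CCCCCCCCCCCCCCCCCCCCCCC)C1 | intermediate (not isolated)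
14 | 4-(tert-butyldimethylsilyloxy)-3-methoxy-5-tricosylphenol | Oc1cc(OC)c(O[Si](C)(C)C(C)(C)C)c(CCCCCCCCCCCCCCCCCCCCCCC)c1 | intermediate (key-step product)
15 | tert-butyl(2,4-dimethoxy-6-tricosylphenoxy)dimethylsilane | COc1cc(OC)c(O[Si](C)(C)C(C)(C)C)c(CCCCCCCCCCCCCCCCCCCCCCC)c1 | intermediate
16 | 2,4-dimethoxy-6-tricosylphenol | CCCCCCCCCCCCCCCCCCCCCCCc1cc(OC)cc(OC)c1O | target

**Step count**
Total steps: 7. Longest linear sequence: 6 steps (steps 2, 3, 4, 5, 6, 7 from 1-bromodocosane; the branch from dimethyl squarate through steps 1, 3, 4, 5, 6, 7 is equally long).

**Steps most likely to fail**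

Step 3. The C25 alkenyl bromide or its lithio derivative may crystallise from the cold ether, leaving exchange and addition incomplete. The strongly basic alkenyllithium may also attack the labile methyl semisquarate at the vinylogous ester carbonyl or displace methoxide by addition–elimination. The fallback sets out from 7 and changes the organometallic and the way it is made. Direct insertion of Mg (THF, 45 °C, 1,2-dibromoethane activation) should give pentacos-1-en-2-ylmagnesium bromide F1, a less basic nucleophile that stays in solution at higher temperature. It is added to 3 in THF at –40 °C (Grignard 1,2-addition to the ketone-type carbonyl) and quenched with aqueous NH4Cl, and the route is rejoined at 10.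

Step 5. The ring may open with partial inward rotation of the silyloxy group, giving a ketene geometry that cannot close and is consumed by dimerisation or by adventitious nucleophiles. Thermal loss of the silyl group followed by air oxidation of the resulting hydroquinone is a second possibility. The fallback sets out from the free carbinol 10 and moves the differentiation of the two para oxygens from the silyl group to sterics. Thermolysis of 10 (degassed toluene or p-xylene, reflux), where the hydroxyl is an even stronger outward-rotating donor, should give by the same ring expansion 2-methoxy-6-tricosylbenzene-1,4-diol F2, kept reduced by a Na2S2O4 wash. Mono-O-methylation with dimethyl sulfate (1.0 equiv) and K2CO3 in acetone under argon should then occur at the unhindered C4 hydroxyl, which is flanked by two CH. The C1 hydroxyl is flanked by the chain and the methoxy group and hydrogen-bonded to the latter, so it should react more slowly. This gives the target directly, and the route is rejoined at 16.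

Step 6. Once the C4 phenoxide is present, carbonate may cause loss or intermolecular transfer of the aryl silyl group on the C1 oxygen, leading to scrambled or over-methylated material. The fallback sets out from 14 and methylates without any base by Mitsunobu etherification (PPh3, diisopropyl azodicarboxylate, MeOH, THF, 0 °C → rt), so that no free phenoxide is generated. It rejoins the route at 15 and makes no new compound.

**Further compounds**
F1 | step 3 | pentacos-1-en-2-ylmagnesium bromide | C=C([Mg]Br)CCCCCCCCCCCCCCCCCCCCCCC
F2 | step 5 | 2-methoxy-6-tricosylbenzene-1,4-diol | Oc1cc(OC)c(O)c(CCCCCCCCCCCCCCCCCCCCCCC)c1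
F0 | step 6 | none | none
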